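**Retrosynthetic overview**
- The target is the trans-(2S,3S)-2,3-diaryl-2,3-dihydrobenzofuran with OH at C4 and a 6-hydroxybenzofuran-2-yl group at C6. It comes from its tetrabenzyl ether by hydrogenolysis alone.
- Both oxygen heterocycles are opened together. The dihydrofuran ring is cut in a formal [4+1] sense (C2–C3 and C2–O1) to an ortho-quinone methide and a non-racemic sulfonium benzylide. The furan ring is cut at O–C2' to a 2-alkynylphenol.
- The quinone methide is cut again at C3–aryl, to an aryl Grignard reagent and a bis-Boc salicylaldehyde (Boc migration, then elimination). Three fragments therefore meet in one flask.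
- The alkynyl aldehyde comes from a Sonogashira coupling of the 4-triflate of phloroglucinaldehyde with 5-(benzyloxy)-2-ethynylphenol.
- Ring order: all benzene rings are bought. The dihydrofuran ring forms first and the furan ring second, in the same operation.

Assumption: the sense of induction of sulfide 8 follows the usual ylide model (aryl syn to the sulfur lone pair, attack on the face next to the bridgehead C–H and away from CMe2); if the first run gives the antipode, the sulfide from (S)-limonene is used instead.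

**Step 1**
Reactants: 1 2,4,6-trihydroxybenzaldehyde
Product: 2 4-formyl-3,5-dihydroxyphenyl trifluoromethanesulfonate
Conditions: PhNTf2 (1.0 equiv), Et3N (1.1 equiv), THF, 0 °C to rt
Reagents that add atoms: N-phenylbis(trifluoromethanesulfonimide), O=S(=O)(N(c1ccccc1)S(=O)(=O)C(F)(F)F)C(F)(F)F
Why: Chemoselective O-sulfonylation, because the 4-OH is the most acidic hydroxyl (para to the formyl group) and the only one neither chelated to nor flanked by the aldehyde, so its phenoxide takes the triflyl group from one equivalent of the mild donor; no stereocentre is involved.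

**Step 2**
Reactants: 2 4-formyl-3,5-dihydroxyphenyl trifluoromethanesulfonate
Product: 3 4-formyl-3,5-bis[(tert-butoxycarbonyl)oxy]phenyl trifluoromethanesulfonate
Conditions: Boc2O (2.3 equiv), DMAP (10 mol %), THF, 0 °C to rt
Reagents that add atoms: di-tert-butyl dicarbonate, CC(C)(C)OC(=O)OC(=O)OC(C)(C)C
Why: DMAP-catalysed O-acylation turns both ortho phenols into aryl tert-butyl carbonates, which supply the migrating and leaving group for step 6 and make the triflate more electron-poor for step 4.

**Step 3**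
Reactants: 4 4-(benzyloxy)-2-hydroxybenzaldehyde
Product: 5 5-(benzyloxy)-2-ethynylphenol
Conditions: dimethyl (1-diazo-2-oxopropyl)phosphonate (1.3 equiv), K2CO3 (2.5 equiv), MeOH, rt
Reagents that add atoms: dimethyl (1-diazo-2-oxopropyl)phosphonate, COP(=O)(OC)C(=[N+]=[N-])C(C)=O
Why: Ohira–Bestmann (Seyferth–Gilbert) homologation converts the aldehyde into the terminal alkyne under K2CO3/MeOH, which leaves the benzyl ether and the phenol (present as phenoxide) untouched at room temperature.

**Step 4**
Reactants: 3 4-formyl-3,5-bis[(tert-butoxycarbonyl)oxy]phenyl trifluoromethanesulfonate; 5 5-(benzyloxy)-2-ethynylphenol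
Product: 6 4-{[4-(benzyloxy)-2-hydroxyphenyl]ethynyl}-2,6-bis[(tert-butoxycarbonyl)oxy]benzaldehyde
Conditions: PdCl2(PPh3)2 (3 mol %), CuI (5 mol %), Et3N (3 equiv), THF, rt, degassed
Reagents that add atoms: none
Why: Sonogashira coupling, in which the triflate activated by the para-formyl group and two carbonates adds oxidatively to zerovalent palladium at room temperature, where 2-alkynylphenols do not yet cyclise and the hindered aryl carbonates survive Et3N.

**Step 5**
Reactants: 7 [4-(benzyloxy)phenyl]methanol; 8 (1R,4R,5R)-4,7,7-trimethyl-6-thiabicyclo[3.2.1]octane (isothiocineole, the sulfide obtained from (R)-limonene and sulfur)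
Product: 9 (1R,4R,5R,6R)-6-[4-(benzyloxy)benzyl]-4,7,7-trimethyl-6-thiabicyclo[3.2.1]octan-6-ium tetrafluoroborate (benzyl group exo, syn to the one-carbon bridge)
Conditions: HBF4·OEt2 (1.0 equiv), 8 (1.1 equiv), CH2Cl2, 0 °C to rt; precipitation with Et2O
Reagents that add atoms: tetrafluoroboric acid (as its diethyl etherate), [H+].F[B-](F)(F)F
Why: SN1-type S-alkylation, in which the acid ionises the electron-rich benzylic alcohol and the sulfide captures the cation on its exposed exo lone pair, giving one sulfonium diastereomer with a non-nucleophilic counter-ion.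

**Step 6 (key step)**
Reactants: 6 4-{[4-(benzyloxy)-2-hydroxyphenyl]ethynyl}-2,6-bis[(tert-butoxycarbonyl)oxy]benzaldehyde; 9 sulfonium tetrafluoroborate from step 5; 10 1,3-bis(benzyloxy)-5-bromobenzene
Product: 15 (2S,3S)-6-[6-(benzyloxy)-1-benzofuran-2-yl]-2-[4-(benzyloxy)phenyl]-3-[3,5-bis(benzyloxy)phenyl]-2,3-dihydro-1-benzofuran-4-ol, via aryl Grignard reagent 11 (not isolated), via sulfonium benzylide 12 (not isolated), via ortho-quinone methide 13 (not isolated), via alkynylphenol dihydrobenzofuran carbonate 14 (not isolated)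
Conditions: 10, Mg, THF, reflux (gives 11); 11 (2.1 equiv) added to 6, THF, −78 °C, 20 min; 12 [from 9 (1.5 equiv) and LiN(SiMe3)2 (1.45 equiv), THF, −78 °C] added by cannula, −78 to 0 °C over 3 h; then MeOH, Cs2CO3 (5 equiv), CuI (10 mol %), 50 °C, 4 h; same flask, no work-up in between
Reagents that add atoms: none
Why: Proposed new method: the first equivalent of 11 deprotonates the phenol and the second adds to the aldehyde, the alkoxide takes over the neighbouring Boc group and the freed phenoxide expels tert-butyl carbonate to give 13 (the anionic Boc-migration route to ortho-quinone methides), benzylide 12 then adds to the methide carbon through its open face and the phenoxide displaces the sulfide with inversion, so that the sulfide fixes C2 as S while the ring-closing betaine that keeps the two aryl groups apart fixes C3 as S (trans), after which methanolysis of the last carbonate and base/CuI-promoted 5-endo-dig hydroalkoxylation of the alkynylphenoxide close the benzofuran; the closest known reactions are the trans-selective formal [4+1] annulation of ortho-quinone methides with stabilised sulfur ylides, chiral sulfur-ylide epoxidation and cyclopropanation, and the cyclisation of 2-alkynylphenols.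

**Step 7**
Reactants: 15 (2S,3S)-tetrabenzyl ether from step 6
Product: 16 5-[(2S,3S)-4-hydroxy-6-(6-hydroxy-1-benzofuran-2-yl)-2-(4-hydroxyphenyl)-2,3-dihydro-1-benzofuran-3-yl]benzene-1,3-diol (target)
Conditions: H2 (1 atm), Pd/C (10 wt %), EtOAc/MeOH 1:1, rt
Reagents that add atoms: none
Why: Catalytic hydrogenolysis of the four primary benzyl aryl ethers is much faster than cleavage of the secondary ring C2–O bond or reduction of the 2-arylbenzofuran, and the neutral medium leaves both stereocentres untouched.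

**Compound list**
1 | 2,4,6-trihydroxybenzaldehyde | O=Cc1c(O)cc(O)cc1O | starting material
2 | 4-formyl-3,5-dihydroxyphenyl trifluoromethanesulfonate | O=Cc1c(O)cc(OS(=O)(=O)C(F)(F)F)cc1O | intermediate
3 | 4-formyl-3,5-bis[(tert-butoxycarbonyl)oxy]phenyl trifluoromethanesulfonate | O=Cc1c(OC(=O)OC(C)(C)C)cc(OS(=O)(=O)C(F)(F)F)cc1OC(=O)OC(C)(C)C | intermediate
4 | 4-(benzyloxy)-2-hydroxybenzaldehyde | O=Cc1ccc(OCc2ccccc2)cc1O | starting material
5 | 5-(benzyloxy)-2-ethynylphenol | C#Cc1ccc(OCc2ccccc2)cc1O | intermediate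
6 | 4-{[4-(benzyloxy)-2-hydroxyphenyl]ethynyl}-2,6-bis[(tert-butoxycarbonyl)oxy]benzaldehyde | O=Cc1c(OC(=O)OC(C)(C)C)cc(C#Cc2ccc(OCc3ccccc3)cc2O)cc1OC(=O)OC(C)(C)C | intermediate
7 | [4-(benzyloxy)phenyl]methanol | OCc1ccc(OCc2ccccc2)cc1 | starting material
8 | (1R,4R,5R)-4,7,7-trimethyl-6-thiabicyclo[3.2.1]octane (isothiocineole) | C[C@@H]1CC[C@@H]2C[C@H]1SC2(C)C | starting material
9 | (1R,4R,5R,6R)-6-[4-(benzyloxy)benzyl]-4,7,7-trimethyl-6-thiabicyclo[3.2.1]octan-6-ium tetrafluoroborate | C[C@@H]1CC[C@@H]2C[C@H]1[S@@+](Cc1ccc(OCc3ccccc3)cc1)C2(C)C.F[B-](F)(F)F | intermediate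
10 | 1,3-bis(benzyloxy)-5-bromobenzene | Brc1cc(OCc2ccccc2)cc(OCc2ccccc2)c1 | starting material
11 | [3,5-bis(benzyloxy)phenyl]magnesium bromide | Br[Mg]c1cc(OCc2ccccc2)cc(OCc2ccccc2)c1 | intermediate
12 | sulfonium benzylide derived from 9 (same configuration at sulfur) | C[C@@H]1CC[C@@H]2C[C@H]1[S@@+]([CH-]c1ccc(OCc3ccccc3)cc1)C2(C)C | intermediate
13 | (Z)-ortho-quinone methide, aryl group syn to C=O and away from OBoc (drawn as the free phenol, present as its bromomagnesium salt) | O=C1C=C(C#Cc2ccc(OCc3ccccc3)cc2O)C=C(OC(=O)OC(C)(C)C)/C1=C/c1cc(OCc2ccccc2)cc(OCc2ccccc2)c1 | intermediate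
14 | tert-butyl (2S,3S)-6-{[4-(benzyloxy)-2-hydroxyphenyl]ethynyl}-2-[4-(benzyloxy)phenyl]-3-[3,5-bis(benzyloxy)phenyl]-2,3-dihydro-1-benzofuran-4-yl carbonate | c1ccccc1COc1ccc([C@H]2Oc3cc(C#Cc4ccc(OCc5ccccc5)cc4O)cc(OC(=O)OC(C)(C)C)c3[C@@H]2c2cc(OCc3ccccc3)cc(OCc3ccccc3)c2)cc1 | intermediate
15 | (2S,3S)-6-[6-(benzyloxy)-1-benzofuran-2-yl]-2-[4-(benzyloxy)phenyl]-3-[3,5-bis(benzyloxy)phenyl]-2,3-dihydro-1-benzofuran-4-ol | c1ccccc1COc1ccc([C@H]2Oc3cc(-c4cc5ccc(OCc6ccccc6)cc5o4)cc(O)c3[C@@H]2c2cc(OCc3ccccc3)cc(OCc3ccccc3)c2)cc1 | intermediate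
16 | 5-[(2S,3S)-4-hydroxy-6-(6-hydroxy-1-benzofuran-2-yl)-2-(4-hydroxyphenyl)-2,3-dihydro-1-benzofuran-3-yl]benzene-1,3-diol | Oc1ccc([C@H]2Oc3cc(-c4cc5ccc(O)cc5o4)cc(O)c3[C@@H]2c2cc(O)cc(O)c2)cc1 | target

**Step count and risks**
Total steps: 7. Longest linear sequence: 5 (steps 1, 2, 4, 6, 7).

**Step 6 is the most likely to fail.**
- The quinone methide must be released while the benzylide is still alive.
- The trans/cis ratio and the ee of a semi-stabilised ylide in this annulation are untested.
- Any cis isomer is (2S,3R). It must be removed by chromatography and not epimerised with acid, because inversion at C2 would give the enantiomer of 15.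
- The fallback sets out from 6 and comes back at 15. It takes the cascade apart, reverses the ring order and releases the quinone methide from a storable precursor.
- AuCl3 (3 mol %, CH2Cl2, rt) cycloisomerises 6 to 4-[6-(benzyloxy)-1-benzofuran-2-yl]-2,6-bis[(tert-butoxycarbonyl)oxy]benzaldehyde F1.
- Addition of 11 (1.05 equiv, THF, −78 °C), followed by a cold quench with p-toluenesulfinic acid and warming, gives the bench-stable racemic sulfone tert-butyl 5-[6-(benzyloxy)-1-benzofuran-2-yl]-2-{[3,5-bis(benzyloxy)phenyl](4-methylbenzenesulfonyl)methyl}-3-hydroxyphenyl carbonate F2.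
- Cs2CO3 in MeCN at 0 °C then eliminates sulfinate slowly while it generates the ylide from 9 in situ. This gives the 4-O-tert-butyl carbonate of 15 F3, which K2CO3/MeOH converts into 15.

**Step 1 is second.** Triflation may also occur at an ortho hydroxyl or twice.
- The fallback sets out from 5 and comes back at 6. It by-passes 1 to 3 by fixing the substitution pattern through nucleophilic aromatic substitution instead of hydroxyl discrimination.
- Commercial 4-bromo-2,6-difluorobenzaldehyde reacts with BnOH/NaH in DMF to give 2,6-bis(benzyloxy)-4-bromobenzaldehyde F4.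
- BCl3 (CH2Cl2, −78 to 0 °C) gives 4-bromo-2,6-dihydroxybenzaldehyde F5.
- Boc2O/DMAP gives 4-bromo-2,6-bis[(tert-butoxycarbonyl)oxy]benzaldehyde F6.
- F6 couples with 5 (PdCl2(PhCN)2/P(t-Bu)3, CuI, Et3N, dioxane, rt) to give 6.

**Step 7 is third.** Possible problems are hydrogenolysis of the benzylic C2–O bond, partial reduction of the benzofuran, and catalyst poisoning by traces of sulfide.
- The fallback sets out from 15 and comes back at 16.
- It replaces reduction by Lewis-acid dealkylation: BCl3 (8 equiv) with pentamethylbenzene as cation scavenger, CH2Cl2, −78 °C, then MeOH quench.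
- Any transient opening at C2 recloses trans under control of the unchanged C3. The fallback makes no new compound (F0).

**Further compounds**
F1 | step 6 | 4-[6-(benzyloxy)-1-benzofuran-2-yl]-2,6-bis[(tert-butoxycarbonyl)oxy]benzaldehyde | O=Cc1c(OC(=O)OC(C)(C)C)cc(-c2cc3ccc(OCc4ccccc4)cc3o2)cc1OC(=O)OC(C)(C)C
F2 | step 6 | tert-butyl 5-[6-(benzyloxy)-1-benzofuran-2-yl]-2-{[3,5-bis(benzyloxy)phenyl](4-methylbenzenesulfonyl)methyl}-3-hydroxyphenyl carbonate (racemic) | Cc1ccc(cc1)S(=O)(=O)C(c1cc(OCc2ccccc2)cc(OCc2ccccc2)c1)c1c(O)cc(-c2cc3ccc(OCc4ccccc4)cc3o2)cc1OC(=O)OC(C)(C)C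
F3 | step 6 | tert-butyl (2S,3S)-6-[6-(benzyloxy)-1-benzofuran-2-yl]-2-[4-(benzyloxy)phenyl]-3-[3,5-bis(benzyloxy)phenyl]-2,3-dihydro-1-benzofuran-4-yl carbonate | c1ccccc1COc1ccc([C@H]2Oc3cc(-c4cc5ccc(OCc6ccccc6)cc5o4)cc(OC(=O)OC(C)(C)C)c3[C@@H]2c2cc(OCc3ccccc3)cc(OCc3ccccc3)c2)cc1
F4 | step 1 | 2,6-bis(benzyloxy)-4-bromobenzaldehyde | O=Cc1c(OCc2ccccc2)cc(Br)cc1OCc1ccccc1
F5 | step 1 | 4-bromo-2,6-dihydroxybenzaldehyde | O=Cc1c(O)cc(Br)cc1O
F6 | step 1 | 4-bromo-2,6-bis[(tert-butoxycarbonyl)oxy]benzaldehyde | O=Cc1c(OC(=O)OC(C)(C)C)cc(Br)cc1OC(=O)OC(C)(C)C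
F0 | step 7 | none | none
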